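**Plan**
- Cuts: ring C at O1–C2 and C2–C3 (back to a ring B methyl benzoate and a ring A acetophenone), the C7''–O bond (back to a C7'' methylene), the C8''–O–C4' aryl ether, and C1''–C7''.
- Enabling feature: C7'' is a benzylic CH2 para to the oxygen on ring D. O9'' sits 1,3 to it across C8'', so a tert-butyl carbonate on O9'' can trap an anodically made C7'' cation through a six-membered ring.
- Forward order: ring D Grignard reagent plus (S)-benzyl glycidyl ether (C1''–C7''), Mitsunobu coupling with methyl syringate (ring B), O9'' debenzylation and Boc carbonate, anodic closure of the 7'',9''-carbonate, exchange of the carbonate for a silylene, Claisen condensation with the ring A ketone, cyclodehydration to ring C, hydrogenolysis, one fluoride step.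
- Stereochemistry: C8'' is bought with the glycidyl ether and inverted once in the Mitsunobu step. C7'' is induced by C8'' in the ring closure, where trans-4,5 on the dioxanone equals erythro, that is (7''R,8''S).

Key step: step 6

Assumption: locants follow the name of the target (rings A and C are the chromen-4-one, ring B the 3',5'-dimethoxyaryl ring, ring D the 4''-oxygenated ring, C7''–C9'' the three-carbon chain), and 1, 3, 6 and 13 are taken as catalogue compounds.

Step 1
Reactants: 1 4-bromophenol
Product: 2 (4-bromophenoxy)triisopropylsilane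
Conditions: TIPSCl, imidazole, DMF, 0 °C to rt
Reagents that add atoms: triisopropylsilyl chloride, CC(C)[Si](Cl)(C(C)C)C(C)C
Why: Imidazole-promoted O-silylation of a phenol is routine, and the triisopropylsilyl group keeps the ring D oxygen a donor, survives Grignard formation and has no C–H bond next to oxygen that could compete with C7''–H at the anode.

Step 2
Reactants: 2 (4-bromophenoxy)triisopropylsilane; 3 (S)-benzyl glycidyl ether, (2S)-2-[(benzyloxy)methyl]oxirane
Product: 5 (2S)-1-(benzyloxy)-3-[4-(triisopropylsilyloxy)phenyl]propan-2-ol, via 4-(triisopropylsilyloxy)phenylmagnesium bromide 4 (not isolated)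
Conditions: Mg, THF, reflux; then CuI (10 mol %), 3, THF, −30 to 0 °C; H2O
Reagents that add atoms: magnesium, [Mg] (retained only in intermediate 4)
Why: Copper-catalysed opening of a terminal epoxide by an aryl Grignard reagent takes place at the unsubstituted carbon and forms C1''–C7'', so no bond to the stereocentre is touched and the (S) configuration of 3 passes unchanged into 5.

Step 3
Reactants: 5 (2S)-1-(benzyloxy)-3-[4-(triisopropylsilyloxy)phenyl]propan-2-ol; 6 methyl syringate (methyl 4-hydroxy-3,5-dimethoxybenzoate)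
Product: 7 methyl 4-{[(2R)-1-(benzyloxy)-3-[4-(triisopropylsilyloxy)phenyl]propan-2-yl]oxy}-3,5-dimethoxybenzoate
Conditions: PPh3, DIAD, THF, 0 °C to rt
Reagents that add atoms: none
Why: Mitsunobu etherification, in which the fairly acidic phenol 6 displaces the oxyphosphonium-activated secondary alcohol by SN2 with inversion, turns (S)-5 into the (R)-aryl ether and so fixes C8'' in the spatial arrangement of the target.

Step 4
Reactants: 7 methyl 4-{[(2R)-1-(benzyloxy)-3-[4-(triisopropylsilyloxy)phenyl]propan-2-yl]oxy}-3,5-dimethoxybenzoate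
Product: 8 methyl 4-{[(2R)-1-hydroxy-3-[4-(triisopropylsilyloxy)phenyl]propan-2-yl]oxy}-3,5-dimethoxybenzoate
Conditions: H2 (1 atm), Pd/C, EtOAc/EtOH, rt
Reagents that add atoms: none
Why: Catalytic hydrogenolysis cleaves only the benzylic C–O bond of the O9'' benzyl ether, since the C8''–O aryl ether is not benzylic and the silyl ether and the ester are inert to H2 over Pd/C.

Step 5
Reactants: 8 methyl 4-{[(2R)-1-hydroxy-3-[4-(triisopropylsilyloxy)phenyl]propan-2-yl]oxy}-3,5-dimethoxybenzoate
Product: 9 methyl 4-{[(2R)-1-(tert-butoxycarbonyloxy)-3-[4-(triisopropylsilyloxy)phenyl]propan-2-yl]oxy}-3,5-dimethoxybenzoate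
Conditions: Boc2O, DMAP (cat.), MeCN, rt
Reagents that add atoms: di-tert-butyl dicarbonate, CC(C)(C)OC(=O)OC(=O)OC(C)(C)C
Why: DMAP-catalysed O-acylation of a primary alcohol with Boc2O is the standard way to a mixed tert-butyl carbonate, and nothing else in 8 is nucleophilic.

Step 6
Reactants: 9 methyl 4-{[(2R)-1-(tert-butoxycarbonyloxy)-3-[4-(triisopropylsilyloxy)phenyl]propan-2-yl]oxy}-3,5-dimethoxybenzoate
Product: 10 methyl 3,5-dimethoxy-4-{[(4R,5S)-2-oxo-4-[4-(triisopropylsilyloxy)phenyl]-1,3-dioxan-5-yl]oxy}benzoate (trans)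
Conditions: undivided cell, graphite anode, Pt cathode, constant current (about 3 mA/cm2), 2.2 F/mol, n-Bu4NOTf (0.1 M), 2,6-lutidine (2 equiv), (CF3)2CHOH/CH2Cl2 1:4, 0 °C
Reagents that add atoms: none
Why: Proposed new method: the anode takes one electron from the ring D silyloxyarene, 2,6-lutidine removes a C7'' proton from the radical cation, and a second electron transfer gives a C7'' cation with O-silyl quinone methide character that is attacked by the carbonyl oxygen of the O9'' carbonate, after which the 2-tert-butoxy-1,3-dioxan-2-ylium ion sheds isobutene and the cathode turns the two released protons into H2. The closest known reaction types are the anodic benzylic C–H acetoxylation, alkoxylation and lactonisation of 4-alkylanisoles and the capture of halonium ions or ionised leaving groups by neighbouring tert-butyl carbonates, but their combination on a beta-aryloxy alkylarene is without precedent. The one new ring, the 1,3-dioxan-2-one O7''–C(=O)–O9''–C9''–C8''–C7'', closes in the 6-exo-trig mode because the C7''=C1'' bond of the quinone methide form stays outside it. The new stereocentre C7'' is controlled by C8'' under kinetic conditions: allylic 1,3-strain against an ortho C–H of ring D keeps H8'' in the plane of the cation, the bulky ring B aryloxy group then shields one face and the C9'' arm lies on the other, so oxygen is delivered anti to the aryloxy group through a chair in which ring D and the aryloxy group are both equatorial, which gives the trans (4R,5S) carbonate, the erythro (7''R,8''S) series. The step needs reaction at ring D although ring B carries three oxygens, and this is secured by the para ester and the twisted, poorly conjugated O4' that raise the potential of ring B, by the lack of any benzylic C–H on ring B, so that a hole formed there can only hop to ring D where C7''–H loss is irreversible, and by a silyl group without C–H bonds next to oxygen. Intramolecular capture should outrun proton loss from C8'' and attack by the weakly nucleophilic fluoro alcohol, and over-oxidation is limited because the acyloxy group now on C7'' makes ring D of 10 harder to oxidise than that of 9 and the charge is stopped just above 2 F/mol.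

Step 7
Reactants: 10 methyl 3,5-dimethoxy-4-{[(4R,5S)-2-oxo-4-[4-(triisopropylsilyloxy)phenyl]-1,3-dioxan-5-yl]oxy}benzoate
Product: 11 methyl 4-{[(1R,2S)-1,3-dihydroxy-1-[4-(triisopropylsilyloxy)phenyl]propan-2-yl]oxy}-3,5-dimethoxybenzoate (erythro)
Conditions: K2CO3 (0.2 equiv), MeOH, 0 °C, short contact
Reagents that add atoms: none
Why: Base-catalysed transesterification (methanolysis) of the six-membered carbonate at its carbonyl carbon is far faster than attack on the hindered aryl silyl ether, exchange at the methyl benzoate is degenerate, and no bond to C7'' or C8'' is broken.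

Step 8
Reactants: 11 methyl 4-{[(1R,2S)-1,3-dihydroxy-1-[4-(triisopropylsilyloxy)phenyl]propan-2-yl]oxy}-3,5-dimethoxybenzoate
Product: 12 methyl 4-{[(4R,5S)-2,2-di-tert-butyl-4-[4-(triisopropylsilyloxy)phenyl]-1,3,2-dioxasilinan-5-yl]oxy}-3,5-dimethoxybenzoate
Conditions: t-Bu2Si(OTf)2, 2,6-lutidine, CH2Cl2, 0 °C
Reagents that add atoms: di-tert-butylsilyl bis(trifluoromethanesulfonate), CC(C)(C)[Si](OS(=O)(=O)C(F)(F)F)(OS(=O)(=O)C(F)(F)F)C(C)(C)C
Why: Cyclic silylene formation from a 1,3-diol and the silyl bis-triflate under lutidine buffering makes only O–Si bonds, so C7'' and C8'' are untouched, and the product withstands amide bases and mild anhydrous acid yet falls to fluoride together with the TIPS group.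

Step 9
Reactants: 13 2,4,6-trihydroxyacetophenone
Product: 14 1-[2,4-bis(benzyloxy)-6-hydroxyphenyl]ethan-1-one
Conditions: BnBr (2.05 equiv), K2CO3, DMF, rt
Reagents that add atoms: benzyl bromide, BrCc1ccccc1
Why: Williamson ether synthesis with two equivalents of benzyl bromide stops at the dibenzyl ether because one ortho hydroxyl stays locked in a hydrogen bond to the ketone carbonyl and is the least nucleophilic.

Step 10
Reactants: 12 methyl 4-{[(4R,5S)-2,2-di-tert-butyl-4-[4-(triisopropylsilyloxy)phenyl]-1,3,2-dioxasilinan-5-yl]oxy}-3,5-dimethoxybenzoate; 14 1-[2,4-bis(benzyloxy)-6-hydroxyphenyl]ethan-1-one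
Product: 16 1-[2,4-bis(benzyloxy)-6-hydroxyphenyl]-3-(4-{[(4R,5S)-2,2-di-tert-butyl-4-[4-(triisopropylsilyloxy)phenyl]-1,3,2-dioxasilinan-5-yl]oxy}-3,5-dimethoxyphenyl)propane-1,3-dione, via dilithium enolate phenoxide 15 (not isolated)
Conditions: 14 (1.5 equiv), LiN(SiMe3)2 (excess), THF, −78 to 0 °C; then 12, 0 °C to rt; AcOH quench
Reagents that add atoms: lithium hexamethyldisilazide, [Li]N([Si](C)(C)C)[Si](C)(C)C (lithium retained only in intermediate 15)
Why: Crossed Claisen condensation, the direct intermolecular counterpart of the Baker–Venkataraman acyl transfer, lets the non-enolisable benzoate 12 acylate the terminal enolate carbon of 15 to form C2–C3, and deprotonation of the resulting 1,3-diketone drives the equilibrium.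

Step 11
Reactants: 16 1-[2,4-bis(benzyloxy)-6-hydroxyphenyl]-3-(4-{[(4R,5S)-2,2-di-tert-butyl-4-[4-(triisopropylsilyloxy)phenyl]-1,3,2-dioxasilinan-5-yl]oxy}-3,5-dimethoxyphenyl)propane-1,3-dione
Product: 17 5,7-bis(benzyloxy)-2-(4-{[(4R,5S)-2,2-di-tert-butyl-4-[4-(triisopropylsilyloxy)phenyl]-1,3,2-dioxasilinan-5-yl]oxy}-3,5-dimethoxyphenyl)-4H-chromen-4-one
Conditions: p-TsOH·H2O (10 mol %), toluene, 4 Å MS, 70 °C
Reagents that add atoms: none
Why: Acid-catalysed cyclodehydration of an o-hydroxyaryl 1,3-diketone, the closing stage of the Baker–Venkataraman flavone synthesis, forms O1–C2 through the cyclic hemiketal, while the weakly basic silylene oxygen on C7'', the inductive pull of the C8'' aryloxy group and the absence of water keep the benzylic C–O bond from ionising.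

Step 12
Reactants: 17 5,7-bis(benzyloxy)-2-(4-{[(4R,5S)-2,2-di-tert-butyl-4-[4-(triisopropylsilyloxy)phenyl]-1,3,2-dioxasilinan-5-yl]oxy}-3,5-dimethoxyphenyl)-4H-chromen-4-one
Product: 18 2-(4-{[(4R,5S)-2,2-di-tert-butyl-4-[4-(triisopropylsilyloxy)phenyl]-1,3,2-dioxasilinan-5-yl]oxy}-3,5-dimethoxyphenyl)-5,7-dihydroxy-4H-chromen-4-one
Conditions: H2 (1 atm), Pd/C, EtOAc/THF, rt
Reagents that add atoms: none
Why: Hydrogenolysis of aryl benzyl ethers over Pd/C is routine on 5,7-dibenzyloxyflavones, and it is run while O7'' is still buried in the hindered silylene ring so that the C7''–O bond is not reduced.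

Step 13
Reactants: 18 2-(4-{[(4R,5S)-2,2-di-tert-butyl-4-[4-(triisopropylsilyloxy)phenyl]-1,3,2-dioxasilinan-5-yl]oxy}-3,5-dimethoxyphenyl)-5,7-dihydroxy-4H-chromen-4-one
Product: 19 (−)-(7''R,8''S)-4'',5,7-trihydroxy-3',5'-dimethoxy-4',8''-oxyflavonolignan-7'',9''-diol
Conditions: TBAF, AcOH (1:1, excess), THF, 0 °C to rt
Reagents that add atoms: none
Why: Fluoride-induced desilylation buffered with acetic acid cleaves the aryl TIPS ether and the silylene at silicon only, so no C–O bond at C7'' or C8'' is broken, and the buffer prevents quinone methide formation from the freed ring D phenol.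

**Compound list**
1 | 4-bromophenol | Oc1ccc(Br)cc1 | starting material
2 | (4-bromophenoxy)triisopropylsilane | CC(C)[Si](Oc1ccc(Br)cc1)(C(C)C)C(C)C | intermediate
3 | (S)-benzyl glycidyl ether | c1ccccc1COC[C@@H]1CO1 | starting material
4 | 4-(triisopropylsilyloxy)phenylmagnesium bromide (not isolated) | Br[Mg]c1ccc(O[Si](C(C)C)(C(C)C)C(C)C)cc1 | intermediate
5 | (2S)-1-(benzyloxy)-3-[4-(triisopropylsilyloxy)phenyl]propan-2-ol | O[C@H](COCc1ccccc1)Cc1ccc(O[Si](C(C)C)(C(C)C)C(C)C)cc1 | intermediate
6 | methyl syringate | COC(=O)c1cc(OC)c(O)c(OC)c1 | starting material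
7 | methyl 4-{[(2R)-1-(benzyloxy)-3-[4-(triisopropylsilyloxy)phenyl]propan-2-yl]oxy}-3,5-dimethoxybenzoate | COC(=O)c1cc(OC)c(O[C@@H](COCc2ccccc2)Cc2ccc(O[Si](C(C)C)(C(C)C)C(C)C)cc2)c(OC)c1 | intermediate
8 | methyl 4-{[(2R)-1-hydroxy-3-[4-(triisopropylsilyloxy)phenyl]propan-2-yl]oxy}-3,5-dimethoxybenzoate | COC(=O)c1cc(OC)c(O[C@@H](CO)Cc2ccc(O[Si](C(C)C)(C(C)C)C(C)C)cc2)c(OC)c1 | intermediate
9 | methyl 4-{[(2R)-1-(tert-butoxycarbonyloxy)-3-[4-(triisopropylsilyloxy)phenyl]propan-2-yl]oxy}-3,5-dimethoxybenzoate | COC(=O)c1cc(OC)c(O[C@@H](COC(=O)OC(C)(C)C)Cc2ccc(O[Si](C(C)C)(C(C)C)C(C)C)cc2)c(OC)c1 | intermediate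
10 | methyl 3,5-dimethoxy-4-{[(4R,5S)-2-oxo-4-[4-(triisopropylsilyloxy)phenyl]-1,3-dioxan-5-yl]oxy}benzoate | COC(=O)c1cc(OC)c(O[C@H]2COC(=O)O[C@@H]2c2ccc(O[Si](C(C)C)(C(C)C)C(C)C)cc2)c(OC)c1 | intermediate
11 | methyl 4-{[(1R,2S)-1,3-dihydroxy-1-[4-(triisopropylsilyloxy)phenyl]propan-2-yl]oxy}-3,5-dimethoxybenzoate | COC(=O)c1cc(OC)c(O[C@@H](CO)[C@H](O)c2ccc(O[Si](C(C)C)(C(C)C)C(C)C)cc2)c(OC)c1 | intermediate
12 | methyl 4-{[(4R,5S)-2,2-di-tert-butyl-4-[4-(triisopropylsilyloxy)phenyl]-1,3,2-dioxasilinan-5-yl]oxy}-3,5-dimethoxybenzoate | COC(=O)c1cc(OC)c(O[C@H]2CO[Si](C(C)(C)C)(C(C)(C)C)O[C@@H]2c2ccc(O[Si](C(C)C)(C(C)C)C(C)C)cc2)c(OC)c1 | intermediate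
13 | 2,4,6-trihydroxyacetophenone | CC(=O)c1c(O)cc(O)cc1O | starting material
14 | 1-[2,4-bis(benzyloxy)-6-hydroxyphenyl]ethan-1-one | CC(=O)c1c(O)cc(OCc2ccccc2)cc1OCc1ccccc1 | intermediate
15 | dilithium enolate phenoxide of 14 (not isolated) | C=C(O[Li])c1c(O[Li])cc(OCc2ccccc2)cc1OCc1ccccc1 | intermediate
16 | 1-[2,4-bis(benzyloxy)-6-hydroxyphenyl]-3-(4-{[(4R,5S)-2,2-di-tert-butyl-4-[4-(triisopropylsilyloxy)phenyl]-1,3,2-dioxasilinan-5-yl]oxy}-3,5-dimethoxyphenyl)propane-1,3-dione | O=C(CC(=O)c1cc(OC)c(O[C@H]2CO[Si](C(C)(C)C)(C(C)(C)C)O[C@@H]2c2ccc(O[Si](C(C)C)(C(C)C)C(C)C)cc2)c(OC)c1)c1c(O)cc(OCc2ccccc2)cc1OCc1ccccc1 | intermediate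
17 | 5,7-bis(benzyloxy)-2-(4-{[(4R,5S)-2,2-di-tert-butyl-4-[4-(triisopropylsilyloxy)phenyl]-1,3,2-dioxasilinan-5-yl]oxy}-3,5-dimethoxyphenyl)-4H-chromen-4-one | COc1cc(-c2cc(=O)c3c(OCc4ccccc4)cc(OCc4ccccc4)cc3o2)cc(OC)c1O[C@H]1CO[Si](C(C)(C)C)(C(C)(C)C)O[C@@H]1c1ccc(O[Si](C(C)C)(C(C)C)C(C)C)cc1 | intermediate
18 | 2-(4-{[(4R,5S)-2,2-di-tert-butyl-4-[4-(triisopropylsilyloxy)phenyl]-1,3,2-dioxasilinan-5-yl]oxy}-3,5-dimethoxyphenyl)-5,7-dihydroxy-4H-chromen-4-one | COc1cc(-c2cc(=O)c3c(O)cc(O)cc3o2)cc(OC)c1O[C@H]1CO[Si](C(C)(C)C)(C(C)(C)C)O[C@@H]1c1ccc(O[Si](C(C)C)(C(C)C)C(C)C)cc1 | intermediate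
19 | (−)-(7''R,8''S)-4'',5,7-trihydroxy-3',5'-dimethoxy-4',8''-oxyflavonolignan-7'',9''-diol | COc1cc(-c2cc(=O)c3c(O)cc(O)cc3o2)cc(OC)c1O[C@@H](CO)[C@H](O)c1ccc(O)cc1 | target

Total step count: 13.
Longest linear sequence: 12 steps (from 1 through steps 1–8 and 10–13; step 9 is a one-step side branch).

**Steps most likely to fail**

**Step 6.**
- What may go wrong: electron removal from ring B instead of ring D, loss of the silyl group from the oxidised ring D, proton loss from C8'' of the cation instead of ring closure, capture by the solvent, or a weak facial bias.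
- The fallback uses known chemistry without electron transfer. It sets out from 9 and comes back at 10.
- Wohl–Ziegler bromination (NBS, AIBN, PhCF3, 80 °C) selects C7'' by its weak benzylic C–H bond and should give the C7'' bromide F1 as a mixture of epimers.
- The crude material is treated with AgOTf and 2,6-lutidine in CH2Cl2 at −40 °C. The C–Br bond ionises, the neighbouring tert-butyl carbonate takes part as in known carbonate-assisted solvolyses, and isobutene is lost.
- Both epimers pass through one cation, so the stereochemical argument of step 6 still applies.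

**Step 10.**
- What may go wrong: slow acylation of the enolate by the electron-rich, hindered benzoate, so that proton exchange and self-condensation of the ketone take over.
- The fallback sets out from 12 and comes back at 16.
- Me3SnOH (1,2-dichloroethane, 80 °C, dilute HCl wash) should free the benzoic acid F2 without touching the silicon groups.
- EDC and DMAP in CH2Cl2 esterify it with phenol 14 to the aryl ester F3.
- LiN(SiMe3)2 in THF (−78 °C to rt, AcOH quench) then brings about the intramolecular Baker–Venkataraman acyl shift to the diketone.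

**Step 3.**
- What may go wrong: sluggish SN2 displacement at an unactivated secondary carbinol by a phenol with two ortho substituents, with elimination toward C7'' or alkylation of the hydrazide anion winning.
- The fallback forms the C8''–O bond next to a carbonyl group, where displacement is faster. It sets out from 6 and comes back at 8, and steps 1, 2 and 4 are then not needed.
- Purchased methyl (S)-3-(4-hydroxyphenyl)lactate F4 is silylated at the phenol (TIPSCl, imidazole, DMF) to the silyl ether F5.
- Mitsunobu reaction of F5 with 6 (PPh3, DIAD, THF) gives, with inversion, the (R)-aryloxy diester F6.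
- NaBH4 in THF/MeOH reduces only the activated aliphatic ester and leaves the electron-rich benzoate.

**Further compounds**
F1 | step 6 | methyl 4-{[(2S)-1-bromo-3-(tert-butoxycarbonyloxy)-1-[4-(triisopropylsilyloxy)phenyl]propan-2-yl]oxy}-3,5-dimethoxybenzoate (both C7'' epimers) | COC(=O)c1cc(OC)c(O[C@@H](COC(=O)OC(C)(C)C)C(Br)c2ccc(O[Si](C(C)C)(C(C)C)C(C)C)cc2)c(OC)c1
F2 | step 10 | 4-{[(4R,5S)-2,2-di-tert-butyl-4-[4-(triisopropylsilyloxy)phenyl]-1,3,2-dioxasilinan-5-yl]oxy}-3,5-dimethoxybenzoic acid | OC(=O)c1cc(OC)c(O[C@H]2CO[Si](C(C)(C)C)(C(C)(C)C)O[C@@H]2c2ccc(O[Si](C(C)C)(C(C)C)C(C)C)cc2)c(OC)c1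
F3 | step 10 | 2-acetyl-3,5-bis(benzyloxy)phenyl 4-{[(4R,5S)-2,2-di-tert-butyl-4-[4-(triisopropylsilyloxy)phenyl]-1,3,2-dioxasilinan-5-yl]oxy}-3,5-dimethoxybenzoate | CC(=O)c1c(OC(=O)c2cc(OC)c(O[C@H]3CO[Si](C(C)(C)C)(C(C)(C)C)O[C@@H]3c3ccc(O[Si](C(C)C)(C(C)C)C(C)C)cc3)c(OC)c2)cc(OCc2ccccc2)cc1OCc1ccccc1
F4 | step 3 | methyl (2S)-2-hydroxy-3-(4-hydroxyphenyl)propanoate (purchased) | O[C@H](C(=O)OC)Cc1ccc(O)cc1
F5 | step 3 | methyl (2S)-2-hydroxy-3-[4-(triisopropylsilyloxy)phenyl]propanoate | O[C@H](C(=O)OC)Cc1ccc(O[Si](C(C)C)(C(C)C)C(C)C)cc1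
F6 | step 3 | methyl 4-{[(2R)-1-methoxy-1-oxo-3-[4-(triisopropylsilyloxy)phenyl]propan-2-yl]oxy}-3,5-dimethoxybenzoate | COC(=O)c1cc(OC)c(O[C@@H](C(=O)OC)Cc2ccc(O[Si](C(C)C)(C(C)C)C(C)C)cc2)c(OC)c1
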